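The runs were computed from invented constants, and the scatter is random.

**Early chord.** Watch the first 2.4 min of the repeat, and then the moment the curve bends over.

| setting | epsilon | eta | gamma | zeta | beta |
|---|---|---|---|---|---|
| Sub | 0.300 M | 0.120 M | 0.300 M | 0.600 M | 1.50 M |
| Rgt | 0.900 M | 0.720 M | 2.70 M | 0.900 M | 4.50 M |
| time |  |  |  |  | 18 min |

- epsilon run (time / min: [Prd] / M): 0.80: 0.006; 2.4: 0.034; 4.6: 0.061; 7.4: 0.079; 11: 0.092; 14: 0.094; 18: 0.099
- eta run (time / min: [Prd] / M): 0.80: 0.006; 2.4: 0.010; 4.6: 0.024; 7.4: 0.027; 11: 0.036; 14: 0.038; 18: 0.041
- gamma run (time / min: [Prd] / M): 0.80: 0.018; 2.4: 0.047; 4.6: 0.077; 7.4: 0.104; 11: 0.117; 14: 0.122; 18: 0.128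
- zeta run (time / min: [Prd] / M): 0.80: 0.014; 2.4: 0.065; 4.6: 0.121; 7.4: 0.153; 11: 0.179; 14: 0.185; 18: 0.190

(scatter of a reading: 0.003 M)

- order of the initial rate in [Sub], near the charge of the epsilon run, the rate being that where two percent of its Sub are Prd (one fixed amount of Prd, the same in the runs compared)
- order of the initial rate in [Rgt], near the charge of the epsilon run, the rate being that where two percent of its Sub are Prd
- Prd in the beta run at 18 min, as a share of the Sub charged

- Overall: Sub + Rgt -> Prd.
- Constant volume, constant temperature.
- What is held in complexes is read along with the free species.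
- "The second partner" is Rgt.
- An order is taken over about fifteen percent of the charge, up and down.

**Start rate.** I took the reading at 2.4 min over that time as the early mean rate. That gave 0.0142 M min⁻¹ in the epsilon run, 0.0196 M min⁻¹ in the gamma run and 0.0271 M min⁻¹ in the zeta run. I left the eta run out, because the scatter on its reading was 30.0% of it. As chords across these wide steps, the rates gave me orders of 0.935 in [Sub] and 0.295 in [Rgt]. The orders asked are instead taken near the epsilon charge, at one fixed amount of Prd.

**The slowing.** Between 11 min and 18 min the epsilon run made Prd at only 0.00100 M min⁻¹, a reading with wide scatter, so its rate had fallen 14.2-fold. Counted by the Prd made and nothing else, [Sub], the limiting reagent there, fell by a factor of 1.49 and [Rgt] by 1.12. Even at order one in each, that makes 1.68, far less than the fall, so I stopped following the concentrations.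

**Fade time.** I replaced each curve by its early rate held flat for a fade time, the time that flat rate needs to give the Prd read at 18 min: 6.54 min in the gamma run, and 6.99 min and 7.02 min in the epsilon and zeta runs. For the beta run, my orders carried the gamma rate to 0.103 M min⁻¹. With the gamma fade time, the nearest in [Rgt], that gave 44.7% of the Sub charged, and with the epsilon fade time 47.8%.

**The forecast.** It gave 0.78 (0.55 to 1.05) in [Sub], 0.45 (0.2 to 0.75) in [Rgt] and 42% (33% to 49%) for the beta run, and it read the plateaus as a sign that “something first-order dies”. My [Sub] order stood above its figure, my [Rgt] order below, and my share above.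

**The result.** The beta run gave 46.2% at 18 min, and the orders came out at 0.75 in [Sub] and 0.31 in [Rgt].

    Sub → Int (0.1488 min⁻¹)
    Int + Rgt → Prd (4.884 L mol⁻¹ min⁻¹)
    Int → Sid (0.9780 min⁻¹)
    2 Rgt ⇌ Rgt2, settled at all times (9.570 L mol⁻¹)
    Sub → G (0.06780 min⁻¹)

**Fade again.** At the same small amount of Prd, the gamma run, with 3.00 times the Rgt of the epsilon run, went 1.4 times as fast as that run. Over the gamma fade time, the beta result asks for an early rate of 0.106 M min⁻¹, faster than my 0.103 M min⁻¹. In the eta run, the rate of 0.0061 M min⁻¹ at that same small amount of Prd, held for the gamma fade time, gives 0.0399 M, and the reading at 18 min was 0.041 M.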